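## Analysis of the target

The target is a daucane sesquiterpene diester: a trans-fused hydroazulene made of a cyclopentane (C1–C5) and a cycloheptene (C1, C5–C10) whose only ring alkene is C8=C9, with a methyl group on C8. There are five stereocentres: quaternary C1 (methyl), C4 (tertiary carbinol with isopropyl), C5 (ring-fusion CH), C6 (4-hydroxybenzoate) and C10 (angelate), with configuration 1S,4R,5S,6S,10S in daucane numbering. Taking β as the face of the C1 methyl, the C4 hydroxyl, the C5–C6 bond and the C10 oxygen are β, whereas H5 and the C6 oxygen are α. The sensitive groups are the angelate (Z-to-E isomerisation during acylation or under base), the free phenol, the allylic ester at C10, and the tertiary C4 hydroxyl, which becomes a β-hydroxy ketone whenever C6 is a carbonyl. The synthesis is hard for three reasons: three contiguous substituted carbons (C1, C5, C4) on the five-membered ring, a trans ring fusion, and two secondary oxygens (C6, C10) that need different esters. The strategy rests on the O–C4–C5–C6 unit. The C4 oxygen and the C5–C6 bond are cis on the cyclopentane and C6 carries oxygen, so the unit is a 2-isoxazoline (O on C4, N=C6) in reduced form. That isoxazoline is the syn adduct of a nitrile oxide whose carbon is C6 to a C4=C5 cyclopentene next to the quaternary C1.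

## Retrosynthetic reasoning

**C6 ester and phenol.** Target 34 is traced to its aryl silyl ether 33, and the C6–O acyl bond of 33 is cut to give diol 28 and the protected acid 31 (from 29). The aroyl group is the only one that needs a protecting group, so attaching it last keeps that group in the route for two steps only. The forward acylation has to pick the secondary C6 hydroxyl over the tertiary C4 hydroxyl, which steric hindrance ensures.

**C6 carbinol.** Diol 28 comes from β-hydroxy ketone 27 by forming the C6–H bond. The hydride has to arrive on the β face, which is the more hindered one for an external reagent. The forward reaction therefore has to use the C4 hydroxyl to carry the hydride to C6.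

**N–O bond.** Ketone 27 is the reduced and hydrolysed form of isoxazoline 25. Keeping the heterocycle up to this point hides both the C6 carbonyl and the C4 oxygen. During the ring closure and the C10 chemistry there is then no 1,3-dicarbonyl, no β-leaving group and no β-hydroxy ketone.

**C10 ester and carbinol.** Angelate 25 is cut at the C10–O acyl bond to alcohol 22 and angelic acid 23, and 22 comes from enone 21 by 1,2-reduction. At this stage C6 is still an oxime-type carbon, so the C10 and C6 oxygens are told apart by oxidation level and no protecting group is needed. The forward reduction must add hydride anti to the angular methyl.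

**C8=C9.** Enone 21 is opened at its only ring alkene to diketone 19, which comes from bis-ketal 18. The cut is made here because the alkene is conjugated to the C10 carbonyl, which is the retron of an aldol condensation. The two arms sit trans on the cyclopentane, so only the seven-membered closure is free of strain.

**C5–C6 and C4–O (key disconnection).** Isoxazoline 18 is cut across both bonds to alkene 12 and nitrile oxide 17, which is generated from oxime 15. This one cut removes two stereocentres, one ring and the only C–C bond between the two halves, and it splits the molecule into a C10 and a C5 piece (ketal carbons not counted). The forward reaction has to place oxygen on C4 and carbon on C5, and it has to use the alkene face that carries the C1 methyl.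

**Alkene 12.** The C4–isopropyl bond is cut to enol triflate 10 and Grignard reagent 11. The dioxolane of 10 comes from methyl ketone 9, and the acetyl group of 9 from the 1-silylvinyl group of triflate 7. Triflate 7 comes from silyl enol ether 5, which is the trapped product of a conjugate addition of the vinyl unit of 1 to enone 2. That addition sets C1 by catalyst control, and the trapped enolate fixes the position of the later C4=C5 double bond.

**Oxime 15.** The C=N bond leads back to aldehyde 14 and the aldehyde to commercial ester 13, two routine steps.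

## Alternatives that were turned down

**Alternative 1:** The five-membered ring is built on a preformed seven-membered ring by cutting C4–C5 and C1–C2. In the forward direction, enone A1 (4-silyloxy-3-methylcyclohept-2-enone) is irradiated with allene A2 to give the trans-fused methylenecyclobutane A3. The four-membered ring then has to be enlarged by one carbon and the isopropyl group added to the resulting C4 carbonyl.
- For: the seven-membered ring is present from the start, so no medium-ring closure is needed. C1 and C5 form in one step, the C10 oxygen is already in place, and a twisted excited cycloheptenone tends to give the trans fusion.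
- Against: C5 in A3 is α to the C6 ketone on a strained trans-fused cyclobutane, so epimerisation to the cis isomer is a standing risk. The excited enone can also relax through the trans-cycloalkene and dimerise. The ring enlargement must choose between two migrating bonds. A3 has neither the C8 methyl nor the C8=C9 alkene (C7–C9 are methylenes), so several redox and C–C steps would follow. The absolute configuration depends on a resolved A1.
- Comparison: Alternative 1 is stronger on ring-size certainty and needs no enantioselective catalyst for the quaternary centre. The chosen route offers instead a stereospecific step that sets C4 and C5 with C6 at the right oxidation level, and building blocks that already carry C8, its methyl and the C10 oxygen.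

**Alternative 2:** Both rings are cut at once, at C1–C5 and C6–C7. In the forward direction the tethered yne–vinylcyclopropane A4 is treated with [Rh(CO)2Cl]2 A5 (monovalent rhodium) to give the bicyclo[5.3.0]decadiene A6 in a [5+2] cycloaddition.
- For: it is atom-economical and closes both rings in one catalytic step. The tertiary C4 carbinol is made beforehand on an open chain, and the silyl group marks C6 for later oxidation.
- Against: the alkene carbon that becomes C1 is trisubstituted, which is the least reactive substitution pattern for the alkene end of this cycloaddition. The C1 configuration would rest on 1,4-induction from C4 across the forming ring. C5 ends as an sp2 carbon (C5=C6), so the trans ring fusion must still be set at a tetrasubstituted vinylsilane. A6 has its alkene at C9=C10, no oxygen on C10 and no methyl on C8, so a transposition, an oxidation and a methylation are still missing.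
- Comparison: Alternative 2 reaches the bicyclic skeleton in fewer operations and is the more convergent ring construction. The chosen route is stronger on stereochemical definition (C4 and C5 from one concerted step under control of C1) and on delivering the full oxidation pattern.

**Alternative 3:** The seven-membered ring is cut at C9–C10 and C6–C7. In the forward direction the trans-dialdehyde A7 reacts twice with the bis(allylsilane) A8 under Lewis acid activation to give the 8-methylene diol A9.
- For: one step forms the seven-membered ring, brings C7–C9 with the C8 carbon, and leaves oxygen on both C6 and C10. There is no question of aldol regiochemistry.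
- Against: A7 already contains C1, C4 and C5 in their final configuration, so the hard part of the synthesis is moved into a precursor that is no easier to make than 12. C5 in A7 is an epimerisable α-carbon of an aldehyde with a β-silyloxy group that can be eliminated. After oxidation of both carbinols, the 6,10-dione with the C8 alkene is a vinylogous 1,3-diketone. The alkene can then settle at C7=C8 or C8=C9, and the two ketones need opposite facial outcomes and different esters.
- Comparison: Alternative 3 is stronger on the ring closure itself (one C–C bond-forming step against hydrolysis plus aldol). The chosen route keeps C6 and C10 at different oxidation levels (isoxazoline carbon against ketone) until each has been set and acylated, which removes the differentiation problem.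

Key step: step 8

Remark on the chemistry: the C10 acyl group is read from the double-bond descriptors as (Z)-2-methylbut-2-enoyl (angeloyl); daucane numbering is used for the bicyclic compounds (C1 quaternary with methyl, C4 with isopropyl, C5 ring-fusion CH, C8 with methyl), and β is the face of the C1 methyl.

## Route

Step 1
Reactants: 1 (trimethylsilyl)acetylene; 2 3-methylcyclopent-2-en-1-one
Product: 5 triethyl{[(3S)-3-methyl-3-(1-trimethylsilylvinyl)cyclopent-1-en-1-yl]oxy}silane, via diisobutyl(1-trimethylsilylvinyl)aluminium 3 (not isolated), via aluminium enolate 4 (not isolated)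
Conditions: 1, DIBAL-H, hexanes/THF, 55 °C; then 2, Cu(OTf)2 (5 mol%), chiral sulfonate-bearing imidazolinium salt (NHC precursor, 5 mol%) premixed with Ag2O, THF, 22 °C; then Et3SiOTf, −78 → 0 °C
Reagents that add atoms: triethylsilyl trifluoromethanesulfonate, CC[Si](CC)(CC)OS(=O)(=O)C(F)(F)F
Why: DIBAL-H adds across the silylalkyne with aluminium on the silicon-bearing carbon to give 3, and copper–NHC-catalysed enantioselective conjugate addition transfers the 1-silylvinyl group to the β-carbon of the enone, which creates the quaternary centre (the later C1); the ligand enantiomer is chosen so that the (S) centre results. The silyl triflate traps aluminium enolate 4 on oxygen, which fixes the enol double bond on the side of the quaternary carbon, where the later C4=C5 alkene is needed.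

Step 2
Reactants: 5 triethyl{[(3S)-3-methyl-3-(1-trimethylsilylvinyl)cyclopent-1-en-1-yl]oxy}silane
Product: 7 (3S)-3-methyl-3-(1-trimethylsilylvinyl)cyclopent-1-en-1-yl trifluoromethanesulfonate, via lithium enolate 6 (not isolated)
Conditions: MeLi, THF, 0 °C; then PhNTf2, −78 → 0 °C
Reagents that add atoms: N-phenylbis(trifluoromethanesulfonimide), O=S(=O)(N(c1ccccc1)S(=O)(=O)C(F)(F)F)C(F)(F)F
Why: MeLi cleaves the O–Si bond to the regiodefined lithium enolate 6, which is O-sulfonylated by PhNTf2 before it can equilibrate (enol triflate formation); the vinyl C–Si bond and the quaternary centre are not touched.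

Step 3
Reactants: 7 (3S)-3-methyl-3-(1-trimethylsilylvinyl)cyclopent-1-en-1-yl trifluoromethanesulfonate
Product: 9 (3S)-3-acetyl-3-methylcyclopent-1-en-1-yl trifluoromethanesulfonate, via epoxysilane 8 (not isolated)
Conditions: mCPBA, NaHCO3, CH2Cl2, 0 °C → rt; then 1 M H2SO4, MeOH, 40 °C
Reagents that add atoms: 3-chloroperbenzoic acid, OOC(=O)c1cccc(Cl)c1
Why: The peracid epoxidises the 1,1-disubstituted vinylsilane (Prilezhaev epoxidation) while the electron-poor enol triflate is left alone. Acid opens α,β-epoxysilane 8, and loss of the silyl group gives the enol of the methyl ketone, so the carbonyl ends on the carbon that carried silicon (epoxysilane-to-ketone unmasking).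

Step 4
Reactants: 9 (3S)-3-acetyl-3-methylcyclopent-1-en-1-yl trifluoromethanesulfonate
Product: 10 (3S)-3-methyl-3-(2-methyl-1,3-dioxolan-2-yl)cyclopent-1-en-1-yl trifluoromethanesulfonate
Conditions: TMSOCH2CH2OTMS, TMSOTf (5 mol%), CH2Cl2, −78 → −20 °C
Reagents that add atoms: 1,2-bis(trimethylsilyloxy)ethane, C[Si](C)(C)OCCO[Si](C)(C)C
Why: Silyl-transfer ketalisation under TMSOTf catalysis works at low temperature on the hindered ketone next to the quaternary carbon and does not affect the enol triflate. The dioxolane shields C10 from the Grignard reagent of step 5 and from hypochlorite in step 8, and it becomes the bulky group that directs the cycloaddition.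

Step 5
Reactants: 10 (3S)-3-methyl-3-(2-methyl-1,3-dioxolan-2-yl)cyclopent-1-en-1-yl trifluoromethanesulfonate; 11 isopropylmagnesium bromide
Product: 12 2-methyl-2-[(1S)-1-methyl-3-(propan-2-yl)cyclopent-2-en-1-yl]-1,3-dioxolane
Conditions: Fe(acac)3 (5 mol%), THF/NMP, −30 °C
Reagents that add atoms: none
Why: Iron-catalysed Kumada-type cross-coupling of alkenyl triflates with alkyl Grignard reagents is fast at low temperature, tolerates ketals and keeps the double bond where the triflate was, which gives the trisubstituted C4=C5 alkene with isopropyl on C4.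

Step 6
Reactants: 13 ethyl (2-methyl-1,3-dioxolan-2-yl)acetate
Product: 14 (2-methyl-1,3-dioxolan-2-yl)acetaldehyde
Conditions: DIBAL-H, CH2Cl2, −78 °C; Rochelle salt work-up
Reagents that add atoms: none
Why: Partial reduction of the ester with DIBAL-H at −78 °C stops at the aluminium hemiacetal, which the neighbouring dioxolane oxygen stabilises; the β-ketal aldehyde is used crude because it eliminates readily.

Step 7
Reactants: 14 (2-methyl-1,3-dioxolan-2-yl)acetaldehyde
Product: 15 (2-methyl-1,3-dioxolan-2-yl)acetaldehyde oxime (E/Z mixture)
Conditions: NH2OH (50% aq.), EtOH, 0 °C → rt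
Reagents that add atoms: hydroxylamine, NO
Why: Condensation of the aldehyde with free hydroxylamine gives the aldoxime under neutral conditions that spare the ketal; the E/Z mixture does not matter because both isomers give the same nitrile oxide.

Step 8
Reactants: 12 2-methyl-2-[(1S)-1-methyl-3-(propan-2-yl)cyclopent-2-en-1-yl]-1,3-dioxolane; 15 (2-methyl-1,3-dioxolan-2-yl)acetaldehyde oxime
Product: 18 (3aS,4S,6aR)-4-methyl-4-(2-methyl-1,3-dioxolan-2-yl)-3-[(2-methyl-1,3-dioxolan-2-yl)methyl]-6a-(propan-2-yl)-4,5,6,6a-tetrahydro-3aH-cyclopenta[d][1,2]oxazole, via hydroximoyl chloride 16 (not isolated), via nitrile oxide 17 (not isolated)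
Conditions: aq. NaOCl, CH2Cl2, 0 °C → rt; 15 (3 equiv) added over 12 h by syringe pump to concentrated 12
Reagents that add atoms: none
Why: Hypochlorite chlorinates the oxime to 16 and the basic aqueous phase dehydrochlorinates it to nitrile oxide 17, which adds to the C4=C5 double bond of 12 in a concerted, suprafacial [3+2] (Huisgen) cycloaddition; the closest known reaction type is the intermolecular nitrile oxide cycloaddition to trisubstituted cycloalkenes. The isoxazoline ring closes in the cycloaddition itself, as a [3+2] annulation in which the C5–C6 and C4–O bonds form together across the alkene, so no separate cyclisation mode has to be chosen. C4 and C5 are created cis to each other by the suprafacial addition, and their absolute sense is set by C1, because the dipole must approach the face that carries the small C1 methyl and avoid the face blocked by the fully substituted dioxolanyl group. The step needs three selectivities: regiochemistry (oxygen to the more substituted C4, carbon to C5), which follows the normal orientation of nitrile oxides on trisubstituted alkenes and is reinforced by the lower substitution of C5; facial selectivity, secured by the size difference of the two C1 substituents next to the reacting carbon; and cycloaddition over furoxan dimerisation, secured by a low stationary concentration of 17 in a concentrated solution of 12. Both ketals, including the one in the dipole, are inert to the basic two-phase medium.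

Step 9
Reactants: 18 bis-ketal isoxazoline
Product: 19 1-[(3aS,4S,6aR)-4-acetyl-4-methyl-6a-(propan-2-yl)-4,5,6,6a-tetrahydro-3aH-cyclopenta[d][1,2]oxazol-3-yl]propan-2-one
Conditions: 2 M HCl, THF, 40 °C
Reagents that add atoms: water, O
Why: Acid-catalysed hydrolysis removes both dioxolanes; the 2-isoxazoline is stable to aqueous acid, so C6 and the C4 oxygen stay masked.

Step 10
Reactants: 19 diketone isoxazoline
Product: 21 isoxazoline-bridged dauc-8-en-10-one (C10 ketone conjugated to C8=C9; 1β-methyl; 5α-H; 4β-O–N=C6 ring), via aldol 20 (not isolated)
Conditions: KOH (0.5 equiv), MeOH, 50 °C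
Reagents that add atoms: none
Why: Intramolecular aldol condensation: the C10 methyl ketone can enolise only towards C9, and this enolate adds to the unhindered C8 ketone (7-enolendo-exo-trig, an allowed mode) to give 20, which loses water by E1cB elimination to the conjugated enone. The more acidic C7 position has no productive outlet, because a C7–C10 bond would need a trans-fused bicyclo[3.3.0]octane (C10 and C6 are trans on the cyclopentane), and attack of the C8 methyl on the neopentylic C10 carbonyl is disfavoured.

Step 11
Reactants: 21 isoxazoline-bridged dauc-8-en-10-one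
Product: 22 isoxazoline-bridged dauc-8-en-10β-ol (10S; hydroxyl cis to the C1 methyl)
Conditions: NaBH4, CeCl3·7H2O, MeOH, −78 → −40 °C
Reagents that add atoms: none
Why: Luche reduction gives clean 1,2-reduction of the enone and leaves the C=N bond alone; hydride should add to the α face of C10, anti to the axial angular methyl on C1, which places the new hydroxyl β (10S).

Step 12
Reactants: 22 isoxazoline-bridged dauc-8-en-10β-ol; 23 angelic acid [(Z)-2-methylbut-2-enoic acid]
Product: 25 isoxazoline-bridged 10β-angeloyloxydauc-8-ene, via mixed anhydride 24 (not isolated)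
Conditions: 23, 2,4,6-Cl3C6H2COCl, Et3N, toluene, rt; then 22, toluene, 80 °C
Reagents that add atoms: none
Why: Acylation through the mixed anhydride with 2,4,6-trichlorobenzoic acid (Yamaguchi-type esterification run without a nucleophilic catalyst) esterifies hindered secondary alcohols with angelic acid without Z-to-E isomerisation, because no acylpyridinium species that could add and eliminate at the β-carbon is formed.

Step 13
Reactants: 25 isoxazoline-bridged 10β-angeloyloxydauc-8-ene
Product: 27 10β-angeloyloxy-4β-hydroxydauc-8-en-6-one (5α-H), via hydroxy imine 26 (not isolated)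
Conditions: Mo(CO)6, MeCN/H2O (15:1), 80 °C
Reagents that add atoms: water, O
Why: Mo(CO)6 cleaves the N–O bond reductively, and the resulting β-hydroxy imine 26 is hydrolysed in the wet solvent to the β-hydroxy ketone; the neutral conditions leave the trisubstituted alkene and the enoate untouched, which hydrogenolytic cleavage would not. C4 and C5 keep the configuration fixed in step 8.

Step 14
Reactants: 27 10β-angeloyloxy-4β-hydroxydauc-8-en-6-one
Product: 28 10β-angeloyloxydauc-8-ene-4β,6α-diol (6S)
Conditions: Me4NBH(OAc)3, MeCN/AcOH (1:1), −30 → 0 °C
Reagents that add atoms: none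
Why: Hydroxyl-directed reduction (Evans–Saksena type): the C4 hydroxyl exchanges an acetate on boron, and hydride is delivered through a six-membered transition state to the β face of C6, which gives the 1,3-anti diol with the C6 hydroxyl α (6S); an external hydride would attack the α face instead. The reagent does not reduce esters or isolated alkenes.

Step 15
Reactants: 29 4-hydroxybenzoic acid
Product: 31 4-[(tert-butyldimethylsilyl)oxy]benzoic acid, via bis-silyl derivative 30 (not isolated)
Conditions: TBSCl, imidazole, DMF, rt; then AcOH/THF/H2O, rt
Reagents that add atoms: tert-butyldimethylsilyl chloride, CC(C)(C)[Si](C)(C)Cl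
Why: Both the phenol and the acid are silylated; the silyl ester is far more labile than the aryl silyl ether and is hydrolysed selectively by aqueous acetic acid.

Step 16
Reactants: 28 10β-angeloyloxydauc-8-ene-4β,6α-diol; 31 4-[(tert-butyldimethylsilyl)oxy]benzoic acid
Product: 33 10β-angeloyloxy-6α-{4-[(tert-butyldimethylsilyl)oxy]benzoyloxy}dauc-8-en-4β-ol, via acid chloride 32 (not isolated)
Conditions: 31, (COCl)2, DMF (cat.), CH2Cl2, 0 °C → rt; then 28, Et3N, DMAP, CH2Cl2, rt
Reagents that add atoms: none
Why: Acylation with the acid chloride under DMAP catalysis (nucleophilic acyl-transfer esterification) esterifies the secondary C6 hydroxyl; the tertiary C4 hydroxyl is too hindered to react, and the alkyl angelate is not isomerised by DMAP at room temperature.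

Step 17
Reactants: 33 silyl-protected diester
Product: 34 target, 10β-angeloyloxy-6α-(4-hydroxybenzoyloxy)dauc-8-en-4β-ol (1S,4R,5S,6S,10S)
Conditions: TBAF, AcOH, THF, 0 °C
Reagents that add atoms: none
Why: Fluoride cleaves the aryl silyl ether within minutes; buffering with acetic acid keeps the medium non-basic, so neither ester migrates and the angelate geometry is kept.

## Compound list

1 | (trimethylsilyl)acetylene | C#C[Si](C)(C)C | starting material
2 | 3-methylcyclopent-2-en-1-one | CC1=CC(=O)CC1 | starting material
3 | diisobutyl(1-trimethylsilylvinyl)aluminium | C=C([Si](C)(C)C)[Al](CC(C)C)CC(C)C | intermediate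
4 | diisobutylaluminium (3S)-3-methyl-3-(1-trimethylsilylvinyl)cyclopent-1-en-1-olate | C=C([Si](C)(C)C)[C@@]1(C)CCC(O[Al](CC(C)C)CC(C)C)=C1 | intermediate
5 | triethyl{[(3S)-3-methyl-3-(1-trimethylsilylvinyl)cyclopent-1-en-1-yl]oxy}silane | C=C([Si](C)(C)C)[C@@]1(C)CCC(O[Si](CC)(CC)CC)=C1 | intermediate
6 | lithium (3S)-3-methyl-3-(1-trimethylsilylvinyl)cyclopent-1-en-1-olate | C=C([Si](C)(C)C)[C@@]1(C)CCC(O[Li])=C1 | intermediate
7 | (3S)-3-methyl-3-(1-trimethylsilylvinyl)cyclopent-1-en-1-yl trifluoromethanesulfonate | C=C([Si](C)(C)C)[C@@]1(C)CCC(OS(=O)(=O)C(F)(F)F)=C1 | intermediate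
8 | (3S)-3-methyl-3-[2-(trimethylsilyl)oxiran-2-yl]cyclopent-1-en-1-yl trifluoromethanesulfonate (oxirane epimers) | C[Si](C)(C)C1(CO1)[C@@]2(C)CCC(OS(=O)(=O)C(F)(F)F)=C2 | intermediate
9 | (3S)-3-acetyl-3-methylcyclopent-1-en-1-yl trifluoromethanesulfonate | CC(=O)[C@@]1(C)CCC(OS(=O)(=O)C(F)(F)F)=C1 | intermediate
10 | (3S)-3-methyl-3-(2-methyl-1,3-dioxolan-2-yl)cyclopent-1-en-1-yl trifluoromethanesulfonate | CC1(OCCO1)[C@@]2(C)CCC(OS(=O)(=O)C(F)(F)F)=C2 | intermediate
11 | isopropylmagnesium bromide | CC(C)[Mg]Br | starting material
12 | 2-methyl-2-[(1S)-1-methyl-3-(propan-2-yl)cyclopent-2-en-1-yl]-1,3-dioxolane | CC1(OCCO1)[C@@]2(C)CCC(C(C)C)=C2 | intermediate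
13 | ethyl (2-methyl-1,3-dioxolan-2-yl)acetate | CCOC(=O)CC1(C)OCCO1 | starting material
14 | (2-methyl-1,3-dioxolan-2-yl)acetaldehyde | O=CCC1(C)OCCO1 | intermediate
15 | (2-methyl-1,3-dioxolan-2-yl)acetaldehyde oxime (E/Z) | CC1(CC=NO)OCCO1 | intermediate
16 | N-hydroxy-2-(2-methyl-1,3-dioxolan-2-yl)acetimidoyl chloride | CC1(CC(Cl)=NO)OCCO1 | intermediate
17 | (2-methyl-1,3-dioxolan-2-yl)acetonitrile oxide | CC1(CC#[N+][O-])OCCO1 | intermediate
18 | (3aS,4S,6aR)-4-methyl-4-(2-methyl-1,3-dioxolan-2-yl)-3-[(2-methyl-1,3-dioxolan-2-yl)methyl]-6a-(propan-2-yl)-4,5,6,6a-tetrahydro-3aH-cyclopenta[d][1,2]oxazole | CC1(OCCO1)[C@@]2(C)CC[C@]3(C(C)C)ON=C(CC4(C)OCCO4)[C@H]23 | intermediate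
19 | 1-[(3aS,4S,6aR)-4-acetyl-4-methyl-6a-(propan-2-yl)-4,5,6,6a-tetrahydro-3aH-cyclopenta[d][1,2]oxazol-3-yl]propan-2-one | CC(=O)[C@@]1(C)CC[C@]2(C(C)C)ON=C(CC(C)=O)[C@H]12 | intermediate
20 | isoxazoline-bridged 8-hydroxydaucan-10-one (aldol, C8 epimers) | O=C1CC(C)(O)CC2=NO[C@@]3(C(C)C)CC[C@@]1(C)[C@@H]23 | intermediate
21 | isoxazoline-bridged dauc-8-en-10-one (1S,4R,5S; 4β-O–N=C6) | O=C1C=C(C)CC2=NO[C@@]3(C(C)C)CC[C@@]1(C)[C@@H]23 | intermediate
22 | isoxazoline-bridged dauc-8-en-10β-ol (10S) | O[C@H]1C=C(C)CC2=NO[C@@]3(C(C)C)CC[C@@]1(C)[C@@H]23 | intermediate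
23 | angelic acid, (Z)-2-methylbut-2-enoic acid | C/C=C(/C)C(=O)O | starting material
24 | angelic 2,4,6-trichlorobenzoic anhydride | C/C=C(/C)C(=O)OC(=O)c1c(Cl)cc(Cl)cc1Cl | intermediate
25 | isoxazoline-bridged 10β-angeloyloxydauc-8-ene | C/C=C(/C)C(=O)O[C@H]1C=C(C)CC2=NO[C@@]3(C(C)C)CC[C@@]1(C)[C@@H]23 | intermediate
26 | 10β-angeloyloxy-4β-hydroxydauc-8-en-6-imine | C/C=C(/C)C(=O)O[C@H]1C=C(C)CC(=N)[C@@H]2[C@]1(C)CC[C@@]2(O)C(C)C | intermediate
27 | 10β-angeloyloxy-4β-hydroxydauc-8-en-6-one (5α-H) | C/C=C(/C)C(=O)O[C@H]1C=C(C)CC(=O)[C@@H]2[C@]1(C)CC[C@@]2(O)C(C)C | intermediate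
28 | 10β-angeloyloxydauc-8-ene-4β,6α-diol | C/C=C(/C)C(=O)O[C@H]1C=C(C)C[C@H](O)[C@@H]2[C@]1(C)CC[C@@]2(O)C(C)C | intermediate
29 | 4-hydroxybenzoic acid | OC(=O)c1ccc(O)cc1 | starting material
30 | tert-butyldimethylsilyl 4-[(tert-butyldimethylsilyl)oxy]benzoate | CC(C)(C)[Si](C)(C)OC(=O)c1ccc(O[Si](C)(C)C(C)(C)C)cc1 | intermediate
31 | 4-[(tert-butyldimethylsilyl)oxy]benzoic acid | OC(=O)c1ccc(O[Si](C)(C)C(C)(C)C)cc1 | intermediate
32 | 4-[(tert-butyldimethylsilyl)oxy]benzoyl chloride | ClC(=O)c1ccc(O[Si](C)(C)C(C)(C)C)cc1 | intermediate
33 | 10β-angeloyloxy-6α-{4-[(tert-butyldimethylsilyl)oxy]benzoyloxy}dauc-8-en-4β-ol | C/C=C(/C)C(=O)O[C@H]1C=C(C)C[C@H](OC(=O)c2ccc(O[Si](C)(C)C(C)(C)C)cc2)[C@@H]2[C@]1(C)CC[C@@]2(O)C(C)C | intermediate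
34 | 10β-angeloyloxy-6α-(4-hydroxybenzoyloxy)dauc-8-en-4β-ol, (1S,4R,5S,6S,10S) | C/C=C(/C)C(=O)O[C@H]1C=C(C)C[C@H](OC(=O)c2ccc(O)cc2)[C@@H]2[C@]1(C)CC[C@@]2(O)C(C)C | target

## Step count and least certain steps

Total: 17 steps. Longest linear sequence: 14 steps (steps 1–5, 8–14, 16 and 17); steps 6–7 and 15 are side branches.

**Step 8 (key step).** The most likely failure is slow addition to the doubly hindered alkene (C5 is neopentylic and C4 carries isopropyl). Dimerisation of the dipole to the furoxan then outruns the cycloaddition, and prolonged exposure lets hypochlorite chlorinate the alkene. A second risk is incomplete facial discrimination between the methyl and dioxolanyl faces. Fallback, from 12 back to the route at 19: a small and cheap dipole is used in large excess and the side chain is completed afterwards. Acetonitrile oxide F1, generated from nitroethane with phenyl isocyanate and Et3N in the presence of 12, should give the 3-methylisoxazoline F2. Deprotonation of the exocyclic methyl group with LDA at −78 °C and acylation with N-methoxy-N-methylacetamide should give the keto isoxazoline F3, and hydrolysis of its remaining ketal with aqueous HCl gives 19.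

**Step 10.** Enolisation at the acidic C7 position can hold the substrate in an unreactive form so that the seven-membered closure stalls. The C8 methyl group may close onto C10 instead, or the double bond of the product may drift out of conjugation through the extended enolate. Fallback, from 19 to 21, with the nucleophile and electrophile fixed in advance: the unhindered C8 ketone is converted selectively into the dimethyl ketal F4 (HC(OMe)3, MeOH, PPTS; the neopentylic C10 ketone reacts far more slowly). The C10 methyl ketone is turned into the trimethylsilyl enol ether F5 (LiHMDS, TMSCl, −78 °C). TMSOTf then induces an intramolecular Mukaiyama aldol addition to the ketal-derived oxocarbenium ion to give the β-methoxy ketone F6, and DBU eliminates methanol to give 21.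

**Step 13.** The liberated β-hydroxy ketone is prone to migration of the C8=C9 alkene into conjugation with C6, to epimerisation at C5, and to loss of the C4 hydroxyl by dehydration. Enolisation towards C7 can also expel the allylic angelate in a vinylogous elimination, and the angelate geometry may not survive heating with the metal carbonyl. Fallback, from 22 to 33, with the angelate introduced last so that C10 carries a poor leaving group during the sensitive stage. Alcohol 22 is silylated to the triethylsilyl ether F7 (Et3SiCl, imidazole). N–O cleavage with Mo(CO)6 gives the hydroxy ketone F8, and directed reduction as in step 14 gives the diol F9. Acylation with 32 as in step 16 gives the aroyl ester F10, and AcOH/THF/H2O removes the alkyl silyl ether, leaving the aryl silyl ether, to give the C10 alcohol F11. Angeloylation of F11 with 24 as in step 12 gives 33.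

**Step 14.** The tertiary C4 hydroxyl may exchange onto boron too slowly. The reduction then stalls, or hydride arrives from outside on the α face and the 6β-epimer forms. Fallback, from 27 to 33, which uses the external-hydride preference instead of fighting it: reduction with LiBH(s-Bu)3 from the open α face should give the 6β-alcohol F12. Mitsunobu esterification of F12 with acid 31 (PPh3, DIAD) inverts C6 and gives 33 directly.

**Step 5.** The secondary alkyl–iron intermediate can undergo β-hydride elimination, which leads to reduction of the triflate or to transfer of an n-propyl group. Fallback, from 10 to 12, which avoids an sp3 organometallic with β-hydrogens: Suzuki–Miyaura coupling of 10 with isopropenylboronic acid pinacol ester (Pd(PPh3)4, K3PO4) should give the diene F13. Diimide, generated from 2-nitrobenzenesulfonyl hydrazide and Et3N, then reduces the 1,1-disubstituted double bond of F13 in preference to the trisubstituted ring alkene and gives 12.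

## Further compounds

F1 | step 8 | acetonitrile oxide | CC#[N+][O-]
F2 | step 8 | (3aS,4S,6aR)-3,4-dimethyl-4-(2-methyl-1,3-dioxolan-2-yl)-6a-(propan-2-yl)-4,5,6,6a-tetrahydro-3aH-cyclopenta[d][1,2]oxazole | CC1(OCCO1)[C@@]2(C)CC[C@]3(C(C)C)ON=C(C)[C@H]23
F3 | step 8 | 1-[(3aS,4S,6aR)-4-methyl-4-(2-methyl-1,3-dioxolan-2-yl)-6a-(propan-2-yl)-4,5,6,6a-tetrahydro-3aH-cyclopenta[d][1,2]oxazol-3-yl]propan-2-one | CC1(OCCO1)[C@@]2(C)CC[C@]3(C(C)C)ON=C(CC(C)=O)[C@H]23
F4 | step 10 | 1-[(3aS,4S,6aR)-3-(2,2-dimethoxypropyl)-4-methyl-6a-(propan-2-yl)-4,5,6,6a-tetrahydro-3aH-cyclopenta[d][1,2]oxazol-4-yl]ethan-1-one | CC(=O)[C@@]1(C)CC[C@]2(C(C)C)ON=C(CC(C)(OC)OC)[C@H]12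
F5 | step 10 | trimethylsilyl enol ether of F4 at the C10 methyl ketone | C=C(O[Si](C)(C)C)[C@@]1(C)CC[C@]2(C(C)C)ON=C(CC(C)(OC)OC)[C@H]12
F6 | step 10 | isoxazoline-bridged 8-methoxydaucan-10-one (C8 epimers) | O=C1CC(C)(OC)CC2=NO[C@@]3(C(C)C)CC[C@@]1(C)[C@@H]23
F7 | step 13 | isoxazoline-bridged 10β-(triethylsilyloxy)dauc-8-ene | CC[Si](CC)(CC)O[C@H]1C=C(C)CC2=NO[C@@]3(C(C)C)CC[C@@]1(C)[C@@H]23
F8 | step 13 | 4β-hydroxy-10β-(triethylsilyloxy)dauc-8-en-6-one | CC[Si](CC)(CC)O[C@H]1C=C(C)CC(=O)[C@@H]2[C@]1(C)CC[C@@]2(O)C(C)C
F9 | step 13 | 10β-(triethylsilyloxy)dauc-8-ene-4β,6α-diol | CC[Si](CC)(CC)O[C@H]1C=C(C)C[C@H](O)[C@@H]2[C@]1(C)CC[C@@]2(O)C(C)C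
F10 | step 13 | 6α-{4-[(tert-butyldimethylsilyl)oxy]benzoyloxy}-10β-(triethylsilyloxy)dauc-8-en-4β-ol | CC[Si](CC)(CC)O[C@H]1C=C(C)C[C@H](OC(=O)c2ccc(O[Si](C)(C)C(C)(C)C)cc2)[C@@H]2[C@]1(C)CC[C@@]2(O)C(C)C
F11 | step 13 | 6α-{4-[(tert-butyldimethylsilyl)oxy]benzoyloxy}dauc-8-ene-4β,10β-diol | O[C@H]1C=C(C)C[C@H](OC(=O)c2ccc(O[Si](C)(C)C(C)(C)C)cc2)[C@@H]2[C@]1(C)CC[C@@]2(O)C(C)C
F12 | step 14 | 10β-angeloyloxydauc-8-ene-4β,6β-diol (6-epimer of 28) | C/C=C(/C)C(=O)O[C@H]1C=C(C)C[C@@H](O)[C@@H]2[C@]1(C)CC[C@@]2(O)C(C)C
F13 | step 5 | 2-methyl-2-[(1S)-1-methyl-3-(prop-1-en-2-yl)cyclopent-2-en-1-yl]-1,3-dioxolane | CC1(OCCO1)[C@@]2(C)CCC(C(C)=C)=C2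
A1 | alternative 1 | 4-[(tert-butyldimethylsilyl)oxy]-3-methylcyclohept-2-en-1-one | CC1=CC(=O)CCC[C@@H]1O[Si](C)(C)C(C)(C)C
A2 | alternative 1 | allene (propa-1,2-diene) | C=C=C
A3 | alternative 1 | trans-fused 6-[(tert-butyldimethylsilyl)oxy]-7-methyl-9-methylidenebicyclo[5.2.0]nonan-2-one | C=C1C[C@]2(C)[C@@H](O[Si](C)(C)C(C)(C)C)CCCC(=O)[C@@H]12
A4 | alternative 2 | (E)-yne–vinylcyclopropane: trimethyl{[7-cyclopropyl-6-methyl-3-(propan-2-yl)-1-(trimethylsilyl)hept-6-en-1-yn-3-yl]oxy}silane | C[Si](C)(C)C#C[C@](O[Si](C)(C)C)(C(C)C)CC/C(C)=C/C1CC1
A5 | alternative 2 | di-μ-chlorotetracarbonyldirhodium, [Rh(CO)2Cl]2 | [Rh+].[Rh+].[Cl-].[Cl-].[C-]#[O+].[C-]#[O+].[C-]#[O+].[C-]#[O+]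
A6 | alternative 2 | 1-methyl-4-(propan-2-yl)-6-(trimethylsilyl)-4-[(trimethylsilyl)oxy]bicyclo[5.3.0]deca-5,9-diene (daucane numbering) | C1=CCCC([Si](C)(C)C)=C2[C@]1(C)CC[C@@]2(O[Si](C)(C)C)C(C)C
A7 | alternative 3 | trans-1-methyl-3-(propan-2-yl)-3-[(triethylsilyl)oxy]cyclopentane-1,2-dicarbaldehyde | O=C[C@@H]1[C@@](C)(C=O)CC[C@@]1(O[Si](CC)(CC)CC)C(C)C
A8 | alternative 3 | 2-methylene-1,3-bis(trimethylsilyl)propane | C=C(C[Si](C)(C)C)C[Si](C)(C)C
A9 | alternative 3 | 8-methylidene-4-[(triethylsilyl)oxy]daucane-6,10-diol (C6 and C10 epimers) | OC1CC(=C)CC(O)[C@@H]2[C@]1(C)CC[C@@]2(O[Si](CC)(CC)CC)C(C)C
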